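**Strategy.** Everything rests on the bond between C3 of the central dihydrobenzofuran and C4 of the outer dihydrobenzofuran, an arene carbon meta to both ring oxygens and thus closed to Friedel–Crafts chemistry. The key step, a nickel-catalysed decarboxylative Negishi arylation, joins the halves in one operation; it exploits the benzylic C3 next to the C2 stereocentre: a C3 carboxyl group, activated as N-hydroxyphthalimide ester, leaves as CO2, and the planar C3 radical takes up the outer-ring arylzinc trans to the C2 aryl group, fixing the last stereocentre. The precursors are acid 15, already carrying the benzofuranylethenyl arm, and aryl bromide 27; both dihydrobenzofuran cores come from ring contraction of enantioenriched flavanones.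

Key step: step 17

Remark: all nine phenols are carried as methyl ethers. The sense of induction of the rhodium–bisphosphine catalyst in steps 6 and 12 is assigned by analogy with 1,4-additions to cyclic enones; the ligand antipodes are exchanged if the opposite flavanone enantiomers form.

**Benzofuran arm (steps 1–5)**

Step 1
Reactants: 1 1-bromo-3,5-dimethoxybenzene
Product: 2 1-bromo-2-iodo-3,5-dimethoxybenzene
Conditions: NIS, CF3CO2H (cat.), MeCN, rt
Reagents that add atoms: N-iodosuccinimide, O=C1CCC(=O)N1I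
Why: Electrophilic aromatic iodination takes place at C2, para to one methoxy group and ortho to the other, because the position between the two methoxy groups is the less reactive one in 5-substituted 1,3-dimethoxybenzenes.

Step 2
Reactants: 2 1-bromo-2-iodo-3,5-dimethoxybenzene; 3 1-ethynyl-4-methoxybenzene
Product: 4 1-bromo-3,5-dimethoxy-2-[(4-methoxyphenyl)ethynyl]benzene
Conditions: PdCl2(PPh3)2 (cat.), CuI (cat.), Et3N, THF, 50 °C
Reagents that add atoms: none
Why: The Sonogashira coupling occurs at the C–I bond only, since oxidative addition of zerovalent palladium to the aryl iodide is far faster than to the flanking aryl bromide.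

Step 3
Reactants: 4 1-bromo-3,5-dimethoxy-2-[(4-methoxyphenyl)ethynyl]benzene
Product: 5 4-bromo-3-iodo-6-methoxy-2-(4-methoxyphenyl)-1-benzofuran
Conditions: I2, CH2Cl2, rt; aq. Na2S2O3 work-up
Reagents that add atoms: iodine, II
Why: Electrophilic iodocyclisation of the o-alkynylanisole: the iodonium ion is opened 5-endo-dig by the ortho methoxy oxygen and iodide removes the methyl group from the oxonium ion, which gives the 3-iodobenzofuran and leaves the bromide at C4.

Step 4
Reactants: 5 4-bromo-3-iodo-6-methoxy-2-(4-methoxyphenyl)-1-benzofuran; 6 (3,5-dimethoxyphenyl)boronic acid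
Product: 7 4-bromo-3-(3,5-dimethoxyphenyl)-6-methoxy-2-(4-methoxyphenyl)-1-benzofuran
Conditions: Pd(PPh3)4 (cat.), K2CO3, 1,4-dioxane/H2O, 70 °C
Reagents that add atoms: none
Why: The Suzuki–Miyaura coupling is chemoselective for the C3 iodide over the C4 bromide and installs the 3,5-dimethoxyphenyl group at C3.

Step 5
Reactants: 7 4-bromo-3-(3,5-dimethoxyphenyl)-6-methoxy-2-(4-methoxyphenyl)-1-benzofuran; 8 tributyl(ethenyl)stannane
Product: 9 3-(3,5-dimethoxyphenyl)-4-ethenyl-6-methoxy-2-(4-methoxyphenyl)-1-benzofuran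
Conditions: Pd(PPh3)4 (cat.), toluene, 100 °C
Reagents that add atoms: none
Why: The Stille coupling turns the hindered C4 bromide into the vinyl group under neutral conditions that leave the aryl ethers untouched.

**Central dihydrobenzofuran acid (steps 6–9)**

Step 6
Reactants: 10 6-bromo-4H-chromen-4-one; 11 (4-methoxyphenyl)boronic acid
Product: 12 (2R)-6-bromo-2-(4-methoxyphenyl)-2,3-dihydro-4H-chromen-4-one
Conditions: [Rh(OH)(cod)]2 (cat.), (R)-MeO-F12-BIPHEP, toluene/H2O, 25 °C
Reagents that add atoms: none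
Why: Rhodium-catalysed asymmetric 1,4-addition of the arylboronic acid (Hayashi–Miyaura reaction) to the chromone, in which the aryl–rhodium complex of the chiral bisphosphine adds to one face of the enone and so sets C2 as R; the electron-poor ligand allows room temperature and the aryl bromide is inert to monovalent rhodium.

Step 7
Reactants: 12 (2R)-6-bromo-2-(4-methoxyphenyl)-2,3-dihydro-4H-chromen-4-one
Product: 13 methyl (2R,3R)-5-bromo-2-(4-methoxyphenyl)-2,3-dihydro-1-benzofuran-3-carboxylate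
Conditions: PhI(OAc)2, H2SO4, HC(OMe)3, rt; aqueous work-up
Reagents that add atoms: trimethyl orthoformate, COC(OC)OC
Why: Oxidative ring contraction of the flavanone with a trivalent iodine reagent: the enol ether formed with the orthoformate is attacked at C3 by the iodane, the ring carbon C4a shifts from C4 to C3 as iodobenzene leaves and C4 becomes the ester carbon, so that C2 keeps its configuration and the ester ends up trans to the C2 aryl group.

Step 8
Reactants: 13 methyl (2R,3R)-5-bromo-2-(4-methoxyphenyl)-2,3-dihydro-1-benzofuran-3-carboxylate; 9 3-(3,5-dimethoxyphenyl)-4-ethenyl-6-methoxy-2-(4-methoxyphenyl)-1-benzofuran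
Product: 14 methyl (2R,3R)-5-{(E)-2-[3-(3,5-dimethoxyphenyl)-6-methoxy-2-(4-methoxyphenyl)-1-benzofuran-4-yl]ethenyl}-2-(4-methoxyphenyl)-2,3-dihydro-1-benzofuran-3-carboxylate
Conditions: Pd(OAc)2 (cat.), P(o-tol)3, Et3N, DMF, 100 °C
Reagents that add atoms: none
Why: Mizoroki–Heck reaction of the aryl bromide with the terminal styrene, in which syn insertion and syn β-hydride elimination give the E-alkene.

Step 9
Reactants: 14 stilbene methyl ester (full name in step 8)
Product: 15 (2R,3R)-5-{(E)-2-[3-(3,5-dimethoxyphenyl)-6-methoxy-2-(4-methoxyphenyl)-1-benzofuran-4-yl]ethenyl}-2-(4-methoxyphenyl)-2,3-dihydro-1-benzofuran-3-carboxylic acid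
Conditions: LiOH, THF/MeOH/H2O, rt; then 1 M HCl
Reagents that add atoms: lithium hydroxide, [Li+].[OH-]
Why: Saponification of the methyl ester; C2 is not affected and the configuration at C3 is of no consequence because C3 becomes a radical in step 17.

**Outer dihydrobenzofuran bromide (steps 10–16)**

Step 10
Reactants: 16 1-(2,6-dihydroxy-4-methoxyphenyl)ethan-1-one
Product: 18 5-hydroxy-7-methoxy-4H-chromen-4-one, via enaminone 17 (not isolated)
Conditions: Me2NCH(OMe)2, toluene, 90 °C; then conc. HCl, CH2Cl2, 40 °C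
Reagents that add atoms: N,N-dimethylformamide dimethyl acetal, COC(OC)N(C)C
Why: Condensation of the methyl ketone with the amide acetal gives the enaminone, and acid then induces conjugate addition of one of the two equivalent phenols and loss of dimethylamine to close the chromone ring.

Step 11
Reactants: 18 5-hydroxy-7-methoxy-4H-chromen-4-one
Product: 19 7-methoxy-4-oxo-4H-chromen-5-yl trifluoromethanesulfonate
Conditions: Tf2O, pyridine, CH2Cl2, 0 °C to rt
Reagents that add atoms: trifluoromethanesulfonic anhydride, O=S(=O)(OS(=O)(=O)C(F)(F)F)C(F)(F)F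
Why: Sulfonylation of the remaining chelated phenol gives an aryl triflate that should withstand the rhodium, iodane and nickel–bipyridine steps and marks the carbon that later carries the metal.

Step 12
Reactants: 19 7-methoxy-4-oxo-4H-chromen-5-yl trifluoromethanesulfonate; 11 (4-methoxyphenyl)boronic acid
Product: 20 (2S)-7-methoxy-2-(4-methoxyphenyl)-4-oxo-3,4-dihydro-2H-chromen-5-yl trifluoromethanesulfonate
Conditions: [Rh(OH)(cod)]2 (cat.), (S)-MeO-F12-BIPHEP, toluene/H2O, 25 °C
Reagents that add atoms: none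
Why: Same rhodium-catalysed asymmetric 1,4-addition as in step 6 but with the antipodal ligand, which sets C2 as S; the aryl triflate does not react with monovalent rhodium.

Step 13
Reactants: 20 (2S)-7-methoxy-2-(4-methoxyphenyl)-4-oxo-3,4-dihydro-2H-chromen-5-yl trifluoromethanesulfonate
Product: 21 methyl (2S,3S)-6-methoxy-2-(4-methoxyphenyl)-4-{[(trifluoromethyl)sulfonyl]oxy}-2,3-dihydro-1-benzofuran-3-carboxylate
Conditions: PhI(OAc)2, H2SO4, HC(OMe)3, rt; aqueous work-up
Reagents that add atoms: trimethyl orthoformate, COC(OC)OC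
Why: Same trivalent-iodine ring contraction as in step 7; the migrating carbon C4a is para to the methoxy group, which offsets the ortho triflate, C2 is untouched and the ester forms trans to the C2 aryl group.

Step 14
Reactants: 21 methyl (2S,3S)-6-methoxy-2-(4-methoxyphenyl)-4-{[(trifluoromethyl)sulfonyl]oxy}-2,3-dihydro-1-benzofuran-3-carboxylate
Product: 22 (2S,3S)-6-methoxy-2-(4-methoxyphenyl)-4-{[(trifluoromethyl)sulfonyl]oxy}-2,3-dihydro-1-benzofuran-3-carboxylic acid
Conditions: Me3SnOH, ClCH2CH2Cl, 80 °C; then 1 M HCl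
Reagents that add atoms: trimethyltin hydroxide, C[Sn](C)(C)O
Why: Trimethyltin hydroxide cleaves the methyl ester by way of the tin carboxylate under nearly neutral conditions that spare the aryl triflate.

Step 15
Reactants: 22 triflate acid (full name in step 14); 23 (3,5-dimethoxyphenyl)magnesium chloride
Product: 26 (2S,3S)-3-(3,5-dimethoxyphenyl)-6-methoxy-2-(4-methoxyphenyl)-2,3-dihydro-1-benzofuran-4-yl trifluoromethanesulfonate, via redox-active ester 24 (not isolated), via arylzinc chloride 25 (not isolated)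
Conditions: 22, N-hydroxyphthalimide, DIC, DMAP (cat.), CH2Cl2, rt; separately 23, ZnCl2, LiCl, THF, 0 °C; then NiCl2·glyme (20 mol%), 4,4'-di-tert-butyl-2,2'-bipyridine (40 mol%), THF/DMF, rt; 1 M HCl work-up
Reagents that add atoms: none
Why: Nickel-catalysed decarboxylative Negishi arylation of the N-hydroxyphthalimide ester: single-electron reduction releases CO2 and the benzylic C3 radical, which the aryl–nickel species should capture trans to the C2 aryl group to set C3 as S, while nickel–bipyridine complexes are not expected to insert into the aryl triflate at room temperature.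

Step 16
Reactants: 26 (2S,3S)-3-(3,5-dimethoxyphenyl)-6-methoxy-2-(4-methoxyphenyl)-2,3-dihydro-1-benzofuran-4-yl trifluoromethanesulfonate
Product: 27 (2S,3S)-4-bromo-3-(3,5-dimethoxyphenyl)-6-methoxy-2-(4-methoxyphenyl)-2,3-dihydro-1-benzofuran
Conditions: Pd2(dba)3 (cat.), t-BuBrettPhos, KBr, KF, 1,4-dioxane, 130 °C
Reagents that add atoms: potassium bromide, [K+].[Br-]
Why: Palladium-catalysed triflate-to-bromide exchange: oxidative addition of the aryl triflate, exchange with bromide and C–Br reductive elimination, which the bulky biarylphosphine makes possible; the stereocentres are not involved.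

**Fragment union and deprotection (steps 17–18)**

Step 17
Reactants: 15 benzofuranylethenyl dihydrobenzofuran acid (full name in step 9); 27 (2S,3S)-4-bromo-3-(3,5-dimethoxyphenyl)-6-methoxy-2-(4-methoxyphenyl)-2,3-dihydro-1-benzofuran
Product: 31 (2R,3R)-3-[(2S,3S)-3-(3,5-dimethoxyphenyl)-6-methoxy-2-(4-methoxyphenyl)-2,3-dihydro-1-benzofuran-4-yl]-5-{(E)-2-[3-(3,5-dimethoxyphenyl)-6-methoxy-2-(4-methoxyphenyl)-1-benzofuran-4-yl]ethenyl}-2-(4-methoxyphenyl)-2,3-dihydro-1-benzofuran, via redox-active ester 28 (not isolated), via aryllithium 29 (not isolated), via arylzinc chloride 30 (not isolated)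
Conditions: 15, N-hydroxyphthalimide, DIC, DMAP (cat.), CH2Cl2, rt; separately 27, t-BuLi (2 equiv), THF, −78 °C, then ZnCl2, −78 °C to rt; then NiCl2·glyme (20 mol%), 4,4'-di-tert-butyl-2,2'-bipyridine (40 mol%), THF/DMF, rt; 1 M HCl work-up
Reagents that add atoms: none
Why: The arylzinc 30 transmetalates to nickel and the resulting low-valent aryl–nickel species reduces ester 28 by single-electron transfer, so that the N–O bond breaks, CO2 is lost and a planar benzylic radical forms at C3 of the central ring; the radical recombines with the aryl–nickel species and reductive elimination from trivalent nickel forges the C3–C4 bond. The closest known reaction type is the nickel-catalysed decarboxylative Negishi arylation of N-hydroxyphthalimide esters of secondary and benzylic acids with arylzinc chlorides. No ring is closed. The new stereocentre C3 is set by the neighbouring C2 centre: the 4-methoxyphenyl group on the rigid five-membered ring blocks one face, the aryl group should enter trans and the 2R,3R ring should result, whatever the C3 configuration of acid 15 was. The step needs this diastereoselectivity and a capture of the radical that outruns β-scission of the C2–O bond, dimerisation and addition to the stilbene; the first is secured by the C2 aryl group, the second by the poor overlap of the ring C2–O bond with the radical orbital and by the high nickel loading. Aryl methyl ethers, the benzofuran and the E-alkene are inert to the arylzinc reagent.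

Step 18
Reactants: 31 nona-O-methyl ether of the target (full name in step 17)
Product: 32 CNP0135983.1, the nonaphenol with (2R,3R) central and (2S,3S) outer dihydrobenzofuran and E-alkene
Conditions: BBr3 (excess), CH2Cl2, −78 °C to rt; then H2O
Reagents that add atoms: none
Why: Lewis-acid cleavage of all nine aryl methyl ethers by BBr3; benzylic C2–O bonds that ionise should reclose to the more stable trans rings and the C3 centres are not touched, so that the configuration is kept.

**Compound list**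

1 | 1-bromo-3,5-dimethoxybenzene | COc1cc(OC)cc(Br)c1 | starting material
2 | 1-bromo-2-iodo-3,5-dimethoxybenzene | COc1cc(OC)c(I)c(Br)c1 | intermediate
3 | 1-ethynyl-4-methoxybenzene | C#Cc1ccc(OC)cc1 | starting material
4 | 1-bromo-3,5-dimethoxy-2-[(4-methoxyphenyl)ethynyl]benzene | COc1ccc(C#Cc2c(Br)cc(OC)cc2OC)cc1 | intermediate
5 | 4-bromo-3-iodo-6-methoxy-2-(4-methoxyphenyl)-1-benzofuran | COc1ccc(-c2oc3cc(OC)cc(Br)c3c2I)cc1 | intermediate
6 | (3,5-dimethoxyphenyl)boronic acid | COc1cc(OC)cc(B(O)O)c1 | starting material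
7 | 4-bromo-3-(3,5-dimethoxyphenyl)-6-methoxy-2-(4-methoxyphenyl)-1-benzofuran | COc1ccc(-c2oc3cc(OC)cc(Br)c3c2-c2cc(OC)cc(OC)c2)cc1 | intermediate
8 | tributyl(ethenyl)stannane | C=C[Sn](CCCC)(CCCC)CCCC | starting material
9 | 3-(3,5-dimethoxyphenyl)-4-ethenyl-6-methoxy-2-(4-methoxyphenyl)-1-benzofuran | COc1ccc(-c2oc3cc(OC)cc(C=C)c3c2-c2cc(OC)cc(OC)c2)cc1 | intermediate
10 | 6-bromo-4H-chromen-4-one | O=c1ccoc2ccc(Br)cc12 | starting material
11 | (4-methoxyphenyl)boronic acid | COc1ccc(B(O)O)cc1 | starting material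
12 | (2R)-6-bromo-2-(4-methoxyphenyl)-2,3-dihydro-4H-chromen-4-one | O=C1C[C@H](c2ccc(OC)cc2)Oc2ccc(Br)cc12 | intermediate
13 | methyl (2R,3R)-5-bromo-2-(4-methoxyphenyl)-2,3-dihydro-1-benzofuran-3-carboxylate | Brc1ccc2c(c1)[C@@H](C(=O)OC)[C@H](c1ccc(OC)cc1)O2 | intermediate
14 | methyl (2R,3R)-5-{(E)-2-[3-(3,5-dimethoxyphenyl)-6-methoxy-2-(4-methoxyphenyl)-1-benzofuran-4-yl]ethenyl}-2-(4-methoxyphenyl)-2,3-dihydro-1-benzofuran-3-carboxylate | COc1ccc(-c2oc3cc(OC)cc(/C=C/c4ccc5c(c4)[C@@H](C(=O)OC)[C@H](c4ccc(OC)cc4)O5)c3c2-c2cc(OC)cc(OC)c2)cc1 | intermediate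
15 | (2R,3R)-5-{(E)-2-[3-(3,5-dimethoxyphenyl)-6-methoxy-2-(4-methoxyphenyl)-1-benzofuran-4-yl]ethenyl}-2-(4-methoxyphenyl)-2,3-dihydro-1-benzofuran-3-carboxylic acid | COc1ccc(-c2oc3cc(OC)cc(/C=C/c4ccc5c(c4)[C@@H](C(=O)O)[C@H](c4ccc(OC)cc4)O5)c3c2-c2cc(OC)cc(OC)c2)cc1 | intermediate
16 | 1-(2,6-dihydroxy-4-methoxyphenyl)ethan-1-one | CC(=O)c1c(O)cc(OC)cc1O | starting material
17 | (2E)-1-(2,6-dihydroxy-4-methoxyphenyl)-3-(dimethylamino)prop-2-en-1-one (formed in the flask) | CN(C)/C=C/C(=O)c1c(O)cc(OC)cc1O | intermediate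
18 | 5-hydroxy-7-methoxy-4H-chromen-4-one | COc1cc(O)c2c(c1)occc2=O | intermediate
19 | 7-methoxy-4-oxo-4H-chromen-5-yl trifluoromethanesulfonate | COc1cc(OS(=O)(=O)C(F)(F)F)c2c(c1)occc2=O | intermediate
20 | (2S)-7-methoxy-2-(4-methoxyphenyl)-4-oxo-3,4-dihydro-2H-chromen-5-yl trifluoromethanesulfonate | O=C1C[C@@H](c2ccc(OC)cc2)Oc2cc(OC)cc(OS(=O)(=O)C(F)(F)F)c12 | intermediate
21 | methyl (2S,3S)-6-methoxy-2-(4-methoxyphenyl)-4-{[(trifluoromethyl)sulfonyl]oxy}-2,3-dihydro-1-benzofuran-3-carboxylate | FC(F)(F)S(=O)(=O)Oc1cc(OC)cc2c1[C@H](C(=O)OC)[C@@H](c1ccc(OC)cc1)O2 | intermediate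
22 | (2S,3S)-6-methoxy-2-(4-methoxyphenyl)-4-{[(trifluoromethyl)sulfonyl]oxy}-2,3-dihydro-1-benzofuran-3-carboxylic acid | FC(F)(F)S(=O)(=O)Oc1cc(OC)cc2c1[C@H](C(=O)O)[C@@H](c1ccc(OC)cc1)O2 | intermediate
23 | (3,5-dimethoxyphenyl)magnesium chloride | COc1cc(OC)cc([Mg]Cl)c1 | starting material
24 | 1,3-dioxoisoindolin-2-yl ester of acid 22 (formed in the flask) | FC(F)(F)S(=O)(=O)Oc1cc(OC)cc2c1[C@H](C(=O)ON1C(=O)c3ccccc3C1=O)[C@@H](c1ccc(OC)cc1)O2 | intermediate
25 | (3,5-dimethoxyphenyl)zinc chloride (formed in the flask) | COc1cc(OC)cc([Zn]Cl)c1 | intermediate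
26 | (2S,3S)-3-(3,5-dimethoxyphenyl)-6-methoxy-2-(4-methoxyphenyl)-2,3-dihydro-1-benzofuran-4-yl trifluoromethanesulfonate | FC(F)(F)S(=O)(=O)Oc1cc(OC)cc2c1[C@H](c1cc(OC)cc(OC)c1)[C@@H](c1ccc(OC)cc1)O2 | intermediate
27 | (2S,3S)-4-bromo-3-(3,5-dimethoxyphenyl)-6-methoxy-2-(4-methoxyphenyl)-2,3-dihydro-1-benzofuran | Brc1cc(OC)cc2c1[C@H](c1cc(OC)cc(OC)c1)[C@@H](c1ccc(OC)cc1)O2 | intermediate
28 | 1,3-dioxoisoindolin-2-yl ester of acid 15 (formed in the flask) | COc1ccc(-c2oc3cc(OC)cc(/C=C/c4ccc5c(c4)[C@@H](C(=O)ON4C(=O)c6ccccc6C4=O)[C@H](c4ccc(OC)cc4)O5)c3c2-c2cc(OC)cc(OC)c2)cc1 | intermediate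
29 | [(2S,3S)-3-(3,5-dimethoxyphenyl)-6-methoxy-2-(4-methoxyphenyl)-2,3-dihydro-1-benzofuran-4-yl]lithium (formed in the flask) | [Li]c1cc(OC)cc2c1[C@H](c1cc(OC)cc(OC)c1)[C@@H](c1ccc(OC)cc1)O2 | intermediate
30 | [(2S,3S)-3-(3,5-dimethoxyphenyl)-6-methoxy-2-(4-methoxyphenyl)-2,3-dihydro-1-benzofuran-4-yl]zinc chloride (formed in the flask) | Cl[Zn]c1cc(OC)cc2c1[C@H](c1cc(OC)cc(OC)c1)[C@@H](c1ccc(OC)cc1)O2 | intermediate
31 | (2R,3R)-3-[(2S,3S)-3-(3,5-dimethoxyphenyl)-6-methoxy-2-(4-methoxyphenyl)-2,3-dihydro-1-benzofuran-4-yl]-5-{(E)-2-[3-(3,5-dimethoxyphenyl)-6-methoxy-2-(4-methoxyphenyl)-1-benzofuran-4-yl]ethenyl}-2-(4-methoxyphenyl)-2,3-dihydro-1-benzofuran | COc1ccc(-c2oc3cc(OC)cc(/C=C/c4ccc5c(c4)[C@@H](c4cc(OC)cc6c4[C@H](c4cc(OC)cc(OC)c4)[C@@H](c4ccc(OC)cc4)O6)[C@H](c4ccc(OC)cc4)O5)c3c2-c2cc(OC)cc(OC)c2)cc1 | intermediate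
32 | CNP0135983.1: 5-[(2S,3S)-4-[(2R,3R)-5-{(E)-2-[3-(3,5-dihydroxyphenyl)-6-hydroxy-2-(4-hydroxyphenyl)-1-benzofuran-4-yl]ethenyl}-2-(4-hydroxyphenyl)-2,3-dihydro-1-benzofuran-3-yl]-6-hydroxy-2-(4-hydroxyphenyl)-2,3-dihydro-1-benzofuran-3-yl]benzene-1,3-diol | Oc1ccc(-c2oc3cc(O)cc(/C=C/c4ccc5c(c4)[C@@H](c4cc(O)cc6c4[C@H](c4cc(O)cc(O)c4)[C@@H](c4ccc(O)cc4)O6)[C@H](c4ccc(O)cc4)O5)c3c2-c2cc(O)cc(O)c2)cc1 | target

**Count and risks**

Total step count: 18. Longest linear sequence: 9 steps (10–16, 17, 18; the branch 1–5, 8, 9, 17, 18 is equally long).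

Steps most likely to fail:

1. Step 17. Capture of the encumbered C3 radical by the ortho-substituted aryl–nickel species may be slow, so that reduction, dimerisation or ring opening of the radical and erosion of the trans selectivity take over. The fallback makes the same bond by polar addition and closes the central ring afterwards by a donor/donor carbene C–H insertion; it sets out from 27 and 9 and comes back to the route at 31. 5-Bromosalicylaldehyde is etherified with 4-methoxybenzyl chloride (K2CO3, DMF) to 5-bromo-2-[(4-methoxybenzyl)oxy]benzaldehyde F1. A Mizoroki–Heck reaction of F1 with 9 gives the stilbene aldehyde F2. Aryllithium 29 (from 27 and t-BuLi) adds to F2 to give the diarylmethanol F3, which Dess–Martin periodinane oxidises to the diaryl ketone F4. Hydrazine hydrate (AcOH, n-BuOH, heat) gives the hydrazone F5, and MnO2 oxidises it to the diaryldiazomethane F6. With Rh2(R-PTAD)4 (or its antipode, chosen to set 3R) the carbene should insert into the neighbouring benzylic ether C–H bond to give the cis-(2S,3R)-dihydrobenzofuran F7. Trifluoroacetic acid then epimerises C2 by reversible ionisation of the benzylic C2–O bond and should give the trans isomer 31.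

2. Step 18. During the ninefold ether cleavage, ionisation at the benzylic C2–O bonds and protonation of the stilbene may lead to cyclisation onto the neighbouring resorcinol ring, to ring opening or to incomplete demethylation. The fallback sets out from 31 and comes back at 32. The ethers are cleaved with BCl3 and n-Bu4NI (CH2Cl2, −78 to 0 °C), where iodide takes up the methyl groups so that no strong protic acid builds up. After aqueous work-up the crude polyphenol is acetylated (Ac2O, pyridine, DMAP) to the nonaacetate F8, which is purified by chromatography and then methanolysed (K2CO3, degassed MeOH, rt) to 32.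

3. Step 13. The anisyl group may shift from C2 to C3 (isoflavone formation), the flavanone may be dehydrogenated to the flavone, or the triflate-bearing ring may migrate sluggishly while acid opens the pyranone ring and racemises C2. The fallback makes the migrating ring electron-rich; it sets out from 18 and comes back at 21. Chromone 18 is benzylated (BnBr, K2CO3, DMF) to 5-(benzyloxy)-7-methoxy-4H-chromen-4-one F9. The rhodium-catalysed addition of 11 as in step 12 gives the (2S)-flavanone F10. The same PhI(OAc)2/H2SO4/HC(OMe)3 ring contraction gives the benzyloxy ester F11. Hydrogenolysis (H2, Pd/C, EtOAc) frees the phenol F12, and Tf2O/pyridine converts it to 21.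

Further compounds
F1 | step 17 | 5-bromo-2-[(4-methoxybenzyl)oxy]benzaldehyde | O=Cc1cc(Br)ccc1OCc1ccc(OC)cc1
F2 | step 17 | 5-{(E)-2-[3-(3,5-dimethoxyphenyl)-6-methoxy-2-(4-methoxyphenyl)-1-benzofuran-4-yl]ethenyl}-2-[(4-methoxybenzyl)oxy]benzaldehyde | COc1ccc(-c2oc3cc(OC)cc(/C=C/c4ccc(OCc5ccc(OC)cc5)c(C=O)c4)c3c2-c2cc(OC)cc(OC)c2)cc1
F3 | step 17 | diarylmethanol from 29 and F2 (carbinol carbon as a mixture of epimers; outer ring 2S,3S) | COc1ccc(-c2oc3cc(OC)cc(/C=C/c4ccc(OCc5ccc(OC)cc5)c(C(O)c5cc(OC)cc6c5[C@H](c5cc(OC)cc(OC)c5)[C@@H](c5ccc(OC)cc5)O6)c4)c3c2-c2cc(OC)cc(OC)c2)cc1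
F4 | step 17 | diaryl ketone from F3 | COc1ccc(-c2oc3cc(OC)cc(/C=C/c4ccc(OCc5ccc(OC)cc5)c(C(=O)c5cc(OC)cc6c5[C@H](c5cc(OC)cc(OC)c5)[C@@H](c5ccc(OC)cc5)O6)c4)c3c2-c2cc(OC)cc(OC)c2)cc1
F5 | step 17 | hydrazone of ketone F4 | COc1ccc(-c2oc3cc(OC)cc(/C=C/c4ccc(OCc5ccc(OC)cc5)c(C(=NN)c5cc(OC)cc6c5[C@H](c5cc(OC)cc(OC)c5)[C@@H](c5ccc(OC)cc5)O6)c4)c3c2-c2cc(OC)cc(OC)c2)cc1
F6 | step 17 | diaryldiazomethane from F5 | COc1ccc(-c2oc3cc(OC)cc(/C=C/c4ccc(OCc5ccc(OC)cc5)c(C(=[N+]=[N-])c5cc(OC)cc6c5[C@H](c5cc(OC)cc(OC)c5)[C@@H](c5ccc(OC)cc5)O6)c4)c3c2-c2cc(OC)cc(OC)c2)cc1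
F7 | step 17 | cis isomer of 31 with (2S,3R) central ring | COc1ccc(-c2oc3cc(OC)cc(/C=C/c4ccc5c(c4)[C@@H](c4cc(OC)cc6c4[C@H](c4cc(OC)cc(OC)c4)[C@@H](c4ccc(OC)cc4)O6)[C@@H](c4ccc(OC)cc4)O5)c3c2-c2cc(OC)cc(OC)c2)cc1
F8 | step 18 | nonaacetate of 32 | CC(=O)Oc1ccc(-c2oc3cc(OC(C)=O)cc(/C=C/c4ccc5c(c4)[C@@H](c4cc(OC(C)=O)cc6c4[C@H](c4cc(OC(C)=O)cc(OC(C)=O)c4)[C@@H](c4ccc(OC(C)=O)cc4)O6)[C@H](c4ccc(OC(C)=O)cc4)O5)c3c2-c2cc(OC(C)=O)cc(OC(C)=O)c2)cc1
F9 | step 13 | 5-(benzyloxy)-7-methoxy-4H-chromen-4-one | COc1cc(OCc2ccccc2)c2c(c1)occc2=O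
F10 | step 13 | (2S)-5-(benzyloxy)-7-methoxy-2-(4-methoxyphenyl)-2,3-dihydro-4H-chromen-4-one | O=C1C[C@@H](c2ccc(OC)cc2)Oc2cc(OC)cc(OCc3ccccc3)c12
F11 | step 13 | methyl (2S,3S)-4-(benzyloxy)-6-methoxy-2-(4-methoxyphenyl)-2,3-dihydro-1-benzofuran-3-carboxylate | C(Oc1cc(OC)cc2c1[C@H](C(=O)OC)[C@@H](c1ccc(OC)cc1)O2)c1ccccc1
F12 | step 13 | methyl (2S,3S)-4-hydroxy-6-methoxy-2-(4-methoxyphenyl)-2,3-dihydro-1-benzofuran-3-carboxylate | Oc1cc(OC)cc2c1[C@H](C(=O)OC)[C@@H](c1ccc(OC)cc1)O2
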